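## Retrosynthetic overview

1. Ring atoms are numbered C1 (quaternary carbon), C2=C3, C4 (ester carbon), C5 (tertiary carbinol), C6=C7, C8 (ketone), C9 (bears CH2OH), C10, C11. The single 11-membered ring is closed last, at C7–C8–C9, by carbonylative Stille coupling of an E-vinyl iodide with a Z-alkenylstannane made by hydroxyl-directed trans-hydrostannation of a but-2-yn-1-ol unit.
2. Key bond: the C4–O ester bond, made by stereoretentive palladium/boron-mediated opening of a 2R,3R vinyl epoxy alcohol with senecioic acid. The epoxide comes from Sharpless epoxidation of a 2E,4E-dienol; its CH2OH (C6) is then oxidised and converted by Takai olefination into C6=C7–I.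
3. The dienol comes from Heck coupling of the C1 vinyl group with (E)-3-iodo-2-methylprop-2-en-1-ol.
4. The side-chain carbinol comes from Shi epoxidation of the prenyl end, followed by silyl triflate isomerisation to the allylic silyl ether.
5. C1 is set by NHC–copper SN2' substitution of geranyl diethyl phosphate with a silylpropargyl boronate.

Assumption: the chiral imidazolinium salt, the L-fructose-derived Shi ketone, D-(−)-diisopropyl tartrate and [Cp*RuCl]4 are purchased catalysts or ligands (TBS = tert-butyldimethylsilyl, pin = pinacolato).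

## Route

Step 1
Reactants: 1 1-(trimethylsilyl)propyne; 2 2-isopropoxy-4,4,5,5-tetramethyl-1,3,2-dioxaborolane
Product: 4 trimethyl[3-(4,4,5,5-tetramethyl-1,3,2-dioxaborolan-2-yl)prop-1-yn-1-yl]silane, via silylpropargyllithium 3 (not isolated)
Conditions: n-BuLi, THF, −78 → −20 °C; then 2, −78 °C; HCl in Et2O, −78 °C → rt
Reagents that add atoms: none
Why: Propargylic lithiation of the silylpropyne and electrophilic borylation with the isopropoxyboronate, followed by acid release of isopropanol, gives the silyl-capped propargyl boronate, the silyl group holding the propargyl rather than the allenyl form, and no stereocentre is formed.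

Step 2
Reactants: 5 geraniol
Product: 6 geranyl diethyl phosphate
Conditions: ClP(O)(OEt)2, pyridine, CH2Cl2, 0 °C → rt
Reagents that add atoms: diethyl chlorophosphate, CCOP(=O)(Cl)OCC
Why: Phosphorylation of the primary allylic alcohol gives the E-allylic phosphate needed as the leaving group for copper-catalysed allylic substitution, with no stereocentre formed.

Step 3
Reactants: 6 geranyl diethyl phosphate; 4 trimethyl[3-(4,4,5,5-tetramethyl-1,3,2-dioxaborolan-2-yl)prop-1-yn-1-yl]silane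
Product: 7 (S)-(4-ethenyl-4,8-dimethylnon-7-en-1-yn-1-yl)trimethylsilane
Conditions: CuCl (5 mol %), chiral sulfonate-bearing imidazolinium salt (NHC precursor, 6 mol %), NaOMe (1.5 equiv), THF, 22 °C
Reagents that add atoms: none
Why: In this NHC–copper-catalysed enantioselective SN2' allylic substitution, methoxide activates the boronate and the resulting allenylcopper adds through its CH2 terminus to the γ-carbon of the E-trisubstituted phosphate, the NHC enantiomer being chosen so that the all-carbon quaternary centre C1 is formed as S.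

Step 4
Reactants: 7 (S)-(4-ethenyl-4,8-dimethylnon-7-en-1-yn-1-yl)trimethylsilane
Product: 9 (S)-5-ethenyl-5,9-dimethyldec-8-en-2-yn-1-ol, via lithium acetylide 8 (not isolated)
Conditions: MeLi·LiBr, THF, 0 °C → rt; then (CH2O)n, −78 °C → rt; H2O
Reagents that add atoms: formaldehyde (as paraformaldehyde), C=O
Why: MeLi·LiBr cleaves the alkynyl–silicon bond to the lithium acetylide, which undergoes 1,2-addition to formaldehyde to give the propargylic alcohol without touching the quaternary centre.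

Step 5
Reactants: 9 (S)-5-ethenyl-5,9-dimethyldec-8-en-2-yn-1-ol
Product: 10 (S)-7-[(S)-3,3-dimethyloxiran-2-yl]-5-ethenyl-5-methylhept-2-yn-1-ol
Conditions: L-fructose-derived Shi ketone (30 mol %), Oxone (2KHSO5·KHSO4·K2SO4), K2CO3, Bu4NHSO4, MeCN/dimethoxymethane/aqueous buffer (pH 10.5), 0 °C
Reagents that add atoms: potassium peroxymonosulfate, [K+].[O-]S(=O)(=O)OO
Why: In this Shi asymmetric epoxidation the chiral dioxirane attacks only the electron-rich trisubstituted alkene (the terminal vinyl group and the alkyne are inert) through the spiro transition state, so the S epoxide carbon that becomes the side-chain carbinol is set under reagent control.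

Step 6
Reactants: 10 (S)-7-[(S)-3,3-dimethyloxiran-2-yl]-5-ethenyl-5-methylhept-2-yn-1-ol
Product: 12 (5S,8S)-1,8-bis(TBS-oxy)-5-ethenyl-5,9-dimethyldec-9-en-2-yne, via silyl ether epoxide 11 (not isolated)
Conditions: TBSOTf (2.5 equiv), 2,6-lutidine, toluene, −78 → 0 °C; then DBU, rt
Reagents that add atoms: tert-butyldimethylsilyl trifluoromethanesulfonate, CC(C)(C)[Si](C)(C)OS(=O)(=O)C(F)(F)F
Why: The silyl triflate first silylates the primary alcohol and then activates the epoxide oxygen, and base removes a methyl proton from the tertiary carbon (silyl triflate/amine epoxide-to-allylic silyl ether isomerisation), so the isopropenyl carbinol TBS ether forms with the C–O bond at the stereocentre never broken and S retained.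

Step 7
Reactants: 13 propargyl alcohol
Product: 15 (E)-3-iodo-2-methylprop-2-en-1-ol, via alkenylalane 14 (not isolated)
Conditions: Me3Al (3 equiv), Cp2ZrCl2 (0.25 equiv), CH2Cl2, 0 °C → rt; then I2, THF, −30 → 0 °C; aqueous work-up
Reagents that add atoms: trimethylaluminum, C[Al](C)C; iodine, II
Why: Zirconium-catalysed Negishi carboalumination adds methyl and aluminum syn across the alkyne with aluminum at the terminus, and iodinolysis with retention gives the E-iodoalkene.

Step 8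
Reactants: 12 (5S,8S)-1,8-bis(TBS-oxy)-5-ethenyl-5,9-dimethyldec-9-en-2-yne; 15 (E)-3-iodo-2-methylprop-2-en-1-ol
Product: 16 (2E,4E,6S,9S)-9-(TBS-oxy)-6-[4-(TBS-oxy)but-2-yn-1-yl]-2,6,10-trimethylundeca-2,4,10-trien-1-ol
Conditions: Pd(OAc)2 (10 mol %), Ag2CO3 (1.5 equiv), DMF, 45 °C
Reagents that add atoms: none
Why: In this Mizoroki–Heck coupling the alkenylpalladium iodide inserts at the unhindered CH2 terminus of the vinyl group and syn β-hydride elimination (only C3 hydrogens are available because C1 is quaternary) gives the 2E,4E-dienol with the iodide geometry retained and no new stereocentre.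

Step 9
Reactants: 16 (2E,4E,6S,9S)-9-(TBS-oxy)-6-[4-(TBS-oxy)but-2-yn-1-yl]-2,6,10-trimethylundeca-2,4,10-trien-1-ol
Product: 17 [(2R,3R)-3-{(1E,3S,6S)-6-(TBS-oxy)-3-[4-(TBS-oxy)but-2-yn-1-yl]-3,7-dimethylocta-1,7-dien-1-yl}-2-methyloxiran-2-yl]methanol
Conditions: Ti(OiPr)4 (20 mol %), D-(−)-diisopropyl tartrate (25 mol %), t-BuOOH (decane), 4 Å molecular sieves, CH2Cl2, −25 °C
Reagents that add atoms: tert-butyl hydroperoxide, CC(C)(C)OO
Why: In this Sharpless asymmetric epoxidation the titanium–D-(−)-tartrate complex delivers oxygen only to the alkene next to the free CH2OH (C4=C5) from the face that gives the 2R,3R epoxy alcohol, so C4 (R) and C5 (R) are set under reagent control.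

Step 10
Reactants: 17 [(2R,3R)-3-{(1E,3S,6S)-6-(TBS-oxy)-3-[4-(TBS-oxy)but-2-yn-1-yl]-3,7-dimethylocta-1,7-dien-1-yl}-2-methyloxiran-2-yl]methanol; 18 3-methylbut-2-enoic acid (senecioic acid)
Product: 20 (2R,3R,4E,6S,9S)-9-(TBS-oxy)-6-[4-(TBS-oxy)but-2-yn-1-yl]-1,2-dihydroxy-2,6,10-trimethylundeca-4,10-dien-3-yl 3-methylbut-2-enoate, via cyclic acyloxyborate 19 (not isolated)
Conditions: BH3·SMe2 (1.1 equiv) added to 18 (3.3 equiv), THF, 0 °C → rt; then 17, Pd2(dba)3·CHCl3 (2.5 mol %), PPh3 (12 mol %), THF, 0 °C → rt; pH 7 buffer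
Reagents that add atoms: none
Why: Proposed new method: a boron-tethered, palladium-catalysed stereoretentive 1,2-acyloxylation of a vinyl epoxy alcohol, in which the primary alcohol exchanges onto the triacyloxyborane, zerovalent palladium opens the allylic C4–O bond with inversion to a π-allyl complex whose C5 alkoxide closes onto boron, and the resulting anionic acyloxyborate passes a senecioate to C4 through a seven-membered transition state anti to palladium (second inversion, net retention, C4 R, C5 untouched), attack at C2 being disfavoured by the quaternary C1 and the longer tether while the cyclic borate shields the C5 and C6 hydroxyls from acyl migration; the closest known reactions are palladium-catalysed double-inversion openings of vinyl epoxides with boron-delivered alkoxide or hydroxide, and carboxylate delivery from a triacyloxyborane has not been shown.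

Step 11
Reactants: 20 (2R,3R,4E,6S,9S)-9-(TBS-oxy)-6-[4-(TBS-oxy)but-2-yn-1-yl]-1,2-dihydroxy-2,6,10-trimethylundeca-4,10-dien-3-yl 3-methylbut-2-enoate
Product: 21 (2S,3R,4E,6S,9S)-9-(TBS-oxy)-6-[4-(TBS-oxy)but-2-yn-1-yl]-2-hydroxy-2,6,10-trimethyl-1-oxoundeca-4,10-dien-3-yl 3-methylbut-2-enoate
Conditions: SO3·pyridine, DMSO, i-Pr2NEt, CH2Cl2, 0 °C
Reagents that add atoms: none
Why: Parikh–Doering (activated DMSO) oxidation converts the only oxidisable carbinol, the primary one, into the aldehyde, and since the α-carbon carries no hydrogen C5 cannot epimerise (its descriptor changes to S only through the priority rules).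

Step 12
Reactants: 21 (2S,3R,4E,6S,9S)-9-(TBS-oxy)-6-[4-(TBS-oxy)but-2-yn-1-yl]-2-hydroxy-2,6,10-trimethyl-1-oxoundeca-4,10-dien-3-yl 3-methylbut-2-enoate
Product: 22 (1E,3R,4R,5E,7S,10S)-10-(TBS-oxy)-7-[4-(TBS-oxy)but-2-yn-1-yl]-3-hydroxy-1-iodo-3,7,11-trimethyldodeca-1,5,11-trien-4-yl 3-methylbut-2-enoate
Conditions: CrCl2 (8 equiv), CHI3 (3 equiv), THF/1,4-dioxane, 0 °C → rt
Reagents that add atoms: iodoform, IC(I)I
Why: In this Takai olefination the geminal dichromium species from iodoform adds to the aldehyde and eliminates to the E-vinyl iodide selectively, the free tertiary alcohol and the ester being tolerated.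

Step 13
Reactants: 22 (1E,3R,4R,5E,7S,10S)-10-(TBS-oxy)-7-[4-(TBS-oxy)but-2-yn-1-yl]-3-hydroxy-1-iodo-3,7,11-trimethyldodeca-1,5,11-trien-4-yl 3-methylbut-2-enoate
Product: 23 (1E,3R,4R,5E,7S,10S)-3,10-dihydroxy-7-(4-hydroxybut-2-yn-1-yl)-1-iodo-3,7,11-trimethyldodeca-1,5,11-trien-4-yl 3-methylbut-2-enoate
Conditions: HF·pyridine, pyridine, THF, 0 °C → rt
Reagents that add atoms: none
Why: Buffered fluoride cleavage of both silyl ethers (desilylation driven by Si–F bond formation) frees the propargylic and side-chain alcohols without ester migration or loss of the vinyl iodide.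

Step 14
Reactants: 23 (1E,3R,4R,5E,7S,10S)-3,10-dihydroxy-7-(4-hydroxybut-2-yn-1-yl)-1-iodo-3,7,11-trimethyldodeca-1,5,11-trien-4-yl 3-methylbut-2-enoate
Product: 24 (1E,3R,4R,5E,7S,10S)-3,10-dihydroxy-7-[(2Z)-4-hydroxy-3-(tributylstannyl)but-2-en-1-yl]-1-iodo-3,7,11-trimethyldodeca-1,5,11-trien-4-yl 3-methylbut-2-enoate
Conditions: [Cp*RuCl]4 (2.5 mol %), Bu3SnH (1.15 equiv, slow addition), CH2Cl2, rt
Reagents that add atoms: tributyltin hydride, CCCC[SnH](CCCC)CCCC
Why: In this hydroxyl-directed ruthenium-catalysed trans-hydrostannation, hydrogen bonding of the propargylic OH to the Ru–Cl unit steers tin to the alkyne carbon next to CH2OH and H and Sn add anti, giving the Z-alkenylstannane (tin cis to C11) that the ring Z-enone requires.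

Step 15
Reactants: 24 (1E,3R,4R,5E,7S,10S)-3,10-dihydroxy-7-[(2Z)-4-hydroxy-3-(tributylstannyl)but-2-en-1-yl]-1-iodo-3,7,11-trimethyldodeca-1,5,11-trien-4-yl 3-methylbut-2-enoate
Product: 25 target CNP0311723.1, (1R,2E,4S,6Z,9E,11R)-11-hydroxy-4-[(3S)-3-hydroxy-4-methylpent-4-en-1-yl]-7-(hydroxymethyl)-4,11-dimethyl-8-oxocycloundeca-2,6,9-trien-1-yl 3-methylbut-2-enoate
Conditions: Pd2(dba)3·CHCl3 (10 mol %), AsPh3 (40 mol %), CuI (20 mol %), LiCl, CO (3 atm), N-methylpyrrolidone, 45 °C, syringe-pump addition to 2 mM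
Reagents that add atoms: carbon monoxide, [C-]#[O+]
Why: In this intramolecular carbonylative Stille coupling, oxidative addition to the E-vinyl iodide, CO insertion, copper-assisted transmetalation of the alkenylstannane and reductive elimination all proceed with retention of alkene geometry and close the 11-membered ring as the cross-conjugated dienone with the free hydroxyls tolerated.

## Compound list

1 | 1-(trimethylsilyl)propyne | CC#C[Si](C)(C)C | starting material
2 | 2-isopropoxy-4,4,5,5-tetramethyl-1,3,2-dioxaborolane | CC(C)OB1OC(C)(C)C(C)(C)O1 | starting material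
3 | [3-(trimethylsilyl)prop-2-yn-1-yl]lithium | [Li]CC#C[Si](C)(C)C | intermediate
4 | trimethyl[3-(4,4,5,5-tetramethyl-1,3,2-dioxaborolan-2-yl)prop-1-yn-1-yl]silane | C[Si](C)(C)C#CCB1OC(C)(C)C(C)(C)O1 | intermediate
5 | geraniol, (2E)-3,7-dimethylocta-2,6-dien-1-ol | CC(C)=CCC/C(C)=C/CO | starting material
6 | geranyl diethyl phosphate | CC(C)=CCC/C(C)=C/COP(=O)(OCC)OCC | intermediate
7 | (S)-(4-ethenyl-4,8-dimethylnon-7-en-1-yn-1-yl)trimethylsilane | CC(C)=CCC[C@](CC#C[Si](C)(C)C)(C)C=C | intermediate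
8 | lithium acetylide of (S)-4-ethenyl-4,8-dimethylnon-7-en-1-yne | CC(C)=CCC[C@](CC#C[Li])(C)C=C | intermediate
9 | (S)-5-ethenyl-5,9-dimethyldec-8-en-2-yn-1-ol | CC(C)=CCC[C@](CC#CCO)(C)C=C | intermediate
10 | (S)-7-[(S)-3,3-dimethyloxiran-2-yl]-5-ethenyl-5-methylhept-2-yn-1-ol | CC1(C)O[C@H]1CC[C@](CC#CCO)(C)C=C | intermediate
11 | TBS ether of 10 at the propargylic oxygen | CC1(C)O[C@H]1CC[C@](CC#CCO[Si](C)(C)C(C)(C)C)(C)C=C | intermediate
12 | (5S,8S)-1,8-bis(TBS-oxy)-5-ethenyl-5,9-dimethyldec-9-en-2-yne | C=C(C)[C@@H](O[Si](C)(C)C(C)(C)C)CC[C@](CC#CCO[Si](C)(C)C(C)(C)C)(C)C=C | intermediate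
13 | propargyl alcohol | C#CCO | starting material
14 | dimethylaluminum (E)-3-(dimethylalumanyl)-2-methylprop-2-en-1-olate | C[Al](C)OC/C(C)=C/[Al](C)C | intermediate
15 | (E)-3-iodo-2-methylprop-2-en-1-ol | OC/C(C)=C/I | intermediate
16 | (2E,4E,6S,9S)-9-(TBS-oxy)-6-[4-(TBS-oxy)but-2-yn-1-yl]-2,6,10-trimethylundeca-2,4,10-trien-1-ol | C=C(C)[C@@H](O[Si](C)(C)C(C)(C)C)CC[C@](CC#CCO[Si](C)(C)C(C)(C)C)(C)/C=C/C=C(\C)CO | intermediate
17 | [(2R,3R)-3-{(1E,3S,6S)-6-(TBS-oxy)-3-[4-(TBS-oxy)but-2-yn-1-yl]-3,7-dimethylocta-1,7-dien-1-yl}-2-methyloxiran-2-yl]methanol | C=C(C)[C@@H](O[Si](C)(C)C(C)(C)C)CC[C@](CC#CCO[Si](C)(C)C(C)(C)C)(C)/C=C/[C@H]1O[C@]1(C)CO | intermediate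
18 | 3-methylbut-2-enoic acid (senecioic acid) | CC(C)=CC(=O)O | starting material
19 | 2-(3-methylbut-2-enoyloxy)-1,3,2-dioxaborolane formed on the 1,2-diol of 20, C3 senecioate in place | C=C(C)[C@@H](O[Si](C)(C)C(C)(C)C)CC[C@](CC#CCO[Si](C)(C)C(C)(C)C)(C)/C=C/[C@@H](OC(=O)C=C(C)C)[C@@]1(C)COB(OC(=O)C=C(C)C)O1 | intermediate
20 | (2R,3R,4E,6S,9S)-9-(TBS-oxy)-6-[4-(TBS-oxy)but-2-yn-1-yl]-1,2-dihydroxy-2,6,10-trimethylundeca-4,10-dien-3-yl 3-methylbut-2-enoate | C=C(C)[C@@H](O[Si](C)(C)C(C)(C)C)CC[C@](CC#CCO[Si](C)(C)C(C)(C)C)(C)/C=C/[C@@H](OC(=O)C=C(C)C)[C@](C)(O)CO | intermediate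
21 | (2S,3R,4E,6S,9S)-9-(TBS-oxy)-6-[4-(TBS-oxy)but-2-yn-1-yl]-2-hydroxy-2,6,10-trimethyl-1-oxoundeca-4,10-dien-3-yl 3-methylbut-2-enoate | C=C(C)[C@@H](O[Si](C)(C)C(C)(C)C)CC[C@](CC#CCO[Si](C)(C)C(C)(C)C)(C)/C=C/[C@@H](OC(=O)C=C(C)C)[C@](C)(O)C=O | intermediate
22 | (1E,3R,4R,5E,7S,10S)-10-(TBS-oxy)-7-[4-(TBS-oxy)but-2-yn-1-yl]-3-hydroxy-1-iodo-3,7,11-trimethyldodeca-1,5,11-trien-4-yl 3-methylbut-2-enoate | C=C(C)[C@@H](O[Si](C)(C)C(C)(C)C)CC[C@](CC#CCO[Si](C)(C)C(C)(C)C)(C)/C=C/[C@@H](OC(=O)C=C(C)C)[C@](C)(O)/C=C/I | intermediate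
23 | (1E,3R,4R,5E,7S,10S)-3,10-dihydroxy-7-(4-hydroxybut-2-yn-1-yl)-1-iodo-3,7,11-trimethyldodeca-1,5,11-trien-4-yl 3-methylbut-2-enoate | C=C(C)[C@@H](O)CC[C@](CC#CCO)(C)/C=C/[C@@H](OC(=O)C=C(C)C)[C@](C)(O)/C=C/I | intermediate
24 | (1E,3R,4R,5E,7S,10S)-3,10-dihydroxy-7-[(2Z)-4-hydroxy-3-(tributylstannyl)but-2-en-1-yl]-1-iodo-3,7,11-trimethyldodeca-1,5,11-trien-4-yl 3-methylbut-2-enoate | C=C(C)[C@@H](O)CC[C@](C/C=C(/CO)[Sn](CCCC)(CCCC)CCCC)(C)/C=C/[C@@H](OC(=O)C=C(C)C)[C@](C)(O)/C=C/I | intermediate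
25 | CNP0311723.1, (1R,2E,4S,6Z,9E,11R)-11-hydroxy-4-[(3S)-3-hydroxy-4-methylpent-4-en-1-yl]-7-(hydroxymethyl)-4,11-dimethyl-8-oxocycloundeca-2,6,9-trien-1-yl 3-methylbut-2-enoate | C=C(C)[C@@H](O)CC[C@]1(C)/C=C/[C@@H](OC(=O)C=C(C)C)[C@](C)(O)/C=C/C(=O)/C(CO)=C\C1 | target

## Step count and risks

Total step count: 15. Longest linear sequence: 13 steps (geraniol 5 to 25 through steps 2–6 and 8–15).

**Step 10 (the proposed new reaction).** The carboxylate may fail to transfer, may go to C2, or the π-allyl complex may collapse to a dienol or enone. The fallback uses known chemistry and trades retention on the E series for inversion on the Z series. It sets out from 12. Heck coupling under the step 8 conditions with (Z)-3-iodo-2-methylprop-2-en-1-ol F4 (made from 13 by copper-catalysed anti-carbomagnesiation, MeMgBr/CuI, then I2) gives the 2Z,4E-dienol F5. Sharpless epoxidation with Ti(OiPr)4, D-(−)-diisopropyl tartrate and t-BuOOH gives the cis-epoxy alcohol F6 (C5 R, C4 S). Ti(OiPr)4-mediated opening with 18, which attacks C3 of a 2,3-epoxy alcohol (here C4) with inversion, comes back to the route at 20.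

**Step 8 (Heck coupling).** The alkenylpalladium may add to the internal alkyne instead of the hindered vinyl group. The fallback sets out from 10, where the vinyl group is the only alkene. Ozonolysis (O3, CH2Cl2/MeOH, −78 °C; Me2S) gives the epoxy aldehyde F1. Horner–Wadsworth–Emmons olefination with commercial ethyl (E)-4-(diethoxyphosphoryl)-2-methylbut-2-enoate and LiN(SiMe3)2 in THF gives the epoxy dienoate F2. TBSOTf/2,6-lutidine then DBU, as in step 6, gives the bis-silyl dienoate F3. Reduction with i-Bu2AlH at −78 °C comes back to the route at 16.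

**Step 15 (carbonylative macrocyclisation).** Oligomers, direct coupling without CO, or ionisation of the allylic ester by zerovalent palladium may compete. The fallback closes the ring at C6=C7 by metathesis and sets out from 21. Lombardo methylenation (Zn, CH2Br2, TiCl4) gives the vinyl carbinol F7. HF·pyridine gives the desilylated alkyne triol F8. [Cp*RuCl]4/Bu3SnH gives the alkenylstannane F9. Intermolecular carbonylative Stille coupling with iodoethene under CO (Pd2(dba)3·CHCl3, AsPh3) gives the divinyl ketone F10. Ring-closing metathesis with the second-generation Hoveyda–Grubbs catalyst (H2IMes)Cl2Ru(=CH-C6H4-2-O-i-Pr) in dilute toluene at 80 °C comes back to the route at 25.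

## Further compounds

F1 | step 8 | (S)-2-{2-[(S)-3,3-dimethyloxiran-2-yl]ethyl}-6-hydroxy-2-methylhex-4-ynal | CC1(C)O[C@H]1CC[C@](CC#CCO)(C)C=O
F2 | step 8 | ethyl (2E,4E,6S)-6-{2-[(S)-3,3-dimethyloxiran-2-yl]ethyl}-10-hydroxy-2,6-dimethyldeca-2,4-dien-8-ynoate | CC1(C)O[C@H]1CC[C@](CC#CCO)(C)/C=C/C=C(\C)C(=O)OCC
F3 | step 8 | ethyl (2E,4E,6S,9S)-9-(TBS-oxy)-6-[4-(TBS-oxy)but-2-yn-1-yl]-2,6,10-trimethylundeca-2,4,10-trienoate | C=C(C)[C@@H](O[Si](C)(C)C(C)(C)C)CC[C@](CC#CCO[Si](C)(C)C(C)(C)C)(C)/C=C/C=C(\C)C(=O)OCC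
F4 | step 10 | (Z)-3-iodo-2-methylprop-2-en-1-ol | OC/C(C)=C\I
F5 | step 10 | (2Z,4E,6S,9S)-9-(TBS-oxy)-6-[4-(TBS-oxy)but-2-yn-1-yl]-2,6,10-trimethylundeca-2,4,10-trien-1-ol | C=C(C)[C@@H](O[Si](C)(C)C(C)(C)C)CC[C@](CC#CCO[Si](C)(C)C(C)(C)C)(C)/C=C/C=C(/C)CO
F6 | step 10 | [(2R,3S)-3-{(1E,3S,6S)-6-(TBS-oxy)-3-[4-(TBS-oxy)but-2-yn-1-yl]-3,7-dimethylocta-1,7-dien-1-yl}-2-methyloxiran-2-yl]methanol | C=C(C)[C@@H](O[Si](C)(C)C(C)(C)C)CC[C@](CC#CCO[Si](C)(C)C(C)(C)C)(C)/C=C/[C@@H]1O[C@]1(C)CO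
F7 | step 15 | (3R,4R,5E,7S,10S)-10-(TBS-oxy)-7-[4-(TBS-oxy)but-2-yn-1-yl]-3-hydroxy-3,7,11-trimethyldodeca-1,5,11-trien-4-yl 3-methylbut-2-enoate | C=C(C)[C@@H](O[Si](C)(C)C(C)(C)C)CC[C@](CC#CCO[Si](C)(C)C(C)(C)C)(C)/C=C/[C@@H](OC(=O)C=C(C)C)[C@](C)(O)C=C
F8 | step 15 | (3R,4R,5E,7S,10S)-3,10-dihydroxy-7-(4-hydroxybut-2-yn-1-yl)-3,7,11-trimethyldodeca-1,5,11-trien-4-yl 3-methylbut-2-enoate | C=C(C)[C@@H](O)CC[C@](CC#CCO)(C)/C=C/[C@@H](OC(=O)C=C(C)C)[C@](C)(O)C=C
F9 | step 15 | (3R,4R,5E,7S,10S)-3,10-dihydroxy-7-[(2Z)-4-hydroxy-3-(tributylstannyl)but-2-en-1-yl]-3,7,11-trimethyldodeca-1,5,11-trien-4-yl 3-methylbut-2-enoate | C=C(C)[C@@H](O)CC[C@](C/C=C(/CO)[Sn](CCCC)(CCCC)CCCC)(C)/C=C/[C@@H](OC(=O)C=C(C)C)[C@](C)(O)C=C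
F10 | step 15 | (3R,4R,5E,7S,10S)-3,10-dihydroxy-7-[(2Z)-3-(hydroxymethyl)-4-oxohexa-2,5-dien-1-yl]-3,7,11-trimethyldodeca-1,5,11-trien-4-yl 3-methylbut-2-enoate | C=C(C)[C@@H](O)CC[C@](C/C=C(/CO)C(=O)C=C)(C)/C=C/[C@@H](OC(=O)C=C(C)C)[C@](C)(O)C=C
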